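Slowness at the end of these runs was what I wanted to understand, so I read the gamma run, where partner is the limiting reagent, against the beta run.

| setting | beta | alpha | delta | gamma | theta |
|---|---|---|---|---|---|
| substrate | 0.250 M | 0.130 M | 0.250 M | 0.250 M | 0.250 M |
| partner | 0.250 M | 0.130 M | 0.250 M | 0.120 M | 0.0380 M |
| free catalyst | 0.0130 M | 0.0130 M | 0.0130 M | 0.0130 M | 0.0130 M |
| product |  |  | 0.0750 M |  |  |
| time |  |  |  |  | 160 h |

| beta run: time / h | beta run: [substrate] / M | alpha run: time / h | alpha run: [substrate] / M | delta run: time / h | delta run: [substrate] / M | gamma run: time / h | gamma run: [substrate] / M |
|---|---|---|---|---|---|---|---|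
| 32 | 0.1380 | 32 | 0.0868 | 32 | 0.1478 | 32 | 0.1913 |
| 64 | 0.1131 | 64 | 0.0708 | 64 | 0.1194 | 64 | 0.1744 |
| 96 | 0.1001 | 96 | 0.0667 | 96 | 0.1103 | 96 | 0.1664 |
| 130 | 0.0921 | 130 | 0.0597 | 130 | 0.1063 | 130 | 0.1580 |
| 160 | 0.0896 | 160 | 0.0575 | 160 | 0.1020 | 160 | 0.1595 |

(readings scatter by 0.002 M)

- Overall: substrate + partner -> product, with free catalyst as catalyst.
- Constant volume, constant temperature.
- A reading of a species includes what of it is bound.
- An order is taken over about fifteen percent of the charge, up and down.

* apparent order in [substrate] of the starting rate, round the charge of the beta run (the rate where two percent of its substrate have turned into product) (one fixed amount of product, the same in the runs compared)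
* apparent order in [partner] of the starting rate, round the charge of the beta run (the rate where two percent of its substrate have turned into product)
* the alpha run starts with 0.120 M less of substrate and of partner than the beta run, and with no product. Compared where both hold the same amount of substrate, once fifteen percent of what the alpha run was charged with has turned into product, is the alpha run faster, slower or alike (within a tenth)?
* substrate in the theta run at 160 h, as a share of the substrate charged

Taking the last row and counting each substrate used as one product, I found that the beta run had made 64.2% of its partner charge into product and the gamma run 75.4%, a larger share. Yet by subtraction the gamma run should still hold 0.0295 M of partner while its readings barely move. So I committed to a picture of my own: each partner either goes to product, at a pseudo-first-order constant proportional to substrate, or is wasted at a steady constant.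

Reading down the gamma column, product grew by 0.0587 M in the first 32 h and by 0.0169 M in the next 32.0 h. The ratio of these gains gave a combined decay constant of 0.0389 h⁻¹ for partner. Multiplying that by the gamma share gave a use constant of 0.0293 h⁻¹, and the remainder, 0.00957 h⁻¹, is the wastage constant, the fraction of partner lost per hour whatever the substrate. Dividing the use constant by the mean early substrate of the gamma run gave 0.138 M⁻¹ h⁻¹.

For the theta run I went round twice. At its charged substrate the use constant is 0.0346 h⁻¹, so partner's share going to product is 78.3%, which makes 0.0298 M of product. Putting that back, the mean substrate drops by 0.0149 M, the use constant becomes 0.0325 h⁻¹ and the share 77.3%. Since 160 h spans 6.73 lifetimes of partner, I expected 88.3% of the substrate to remain.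

The forecast gave orders of 0.6 in substrate and 0.95 in partner, called the alpha run faster, and put the theta run at 87.4%, lower than my figure, holding that the “reaction therefore stalls on equilibrium”.

The flask gives orders of 0.82 and 1.0, the alpha run faster, and 87.7% for the theta run.

    free catalyst + substrate ⇌ catalyst-substrate complex, settled at all times (1.010 M⁻¹)
    catalyst-substrate complex + partner → product + free catalyst + by-product (9.684 M⁻¹ h⁻¹)
    free catalyst + product → spent catalyst + product (0.08028 M⁻¹ h⁻¹)
    partner → lost reagent (0.004932 h⁻¹)

In the theta run the substrate consumed comes to 81.1% of the partner charged. That leaves 18.9% of the theta run's partner charge not turned into product, where my wastage constant of 0.00957 h⁻¹ had put the wasted share at 22.7%. The loss of partner shows in the alpha run against the beta run: with the turning of partner into lost reagent taken away, the rate of the alpha run over that of the beta run at the same amount of substrate falls from 2.4 to 1.4.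

(The readings were computed with made-up constants, noise included.)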